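**Plan**
Locants (stenine type): C1–C2–C3–N4–C5…C8–C9–C9a(=O); C10 (Et)–C11 (O)–C12–C13 (Me)–C14 form lactone ring D with O; C18–C21 form side-chain lactone ring E.
Enabling feature: the quaternary cyclopentane carbon C9 (ring C1/C9/C10/C11/C12) carries the lactam carbonyl C9a, and the lactam nitrogen is tied back through C3–C2 to ring carbon C1. A 1,2-shift of C1 between C9a and C9 therefore interconverts the bridged cyclopenta-lactam with an ordinary cyclohexanone-derived iminium ion (ring A: C1, C9a, C9, C10, C11, C12), the presumed biogenetic pinacol-type contraction of a tuberostemonine-type ring.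
Cuts, in retro order: O–Si and C19=C20 (adjustments); C1–C9 moved back to C1–C9a together with N4–C5; N4=C9a; C3–C18; C3=N; C8–C9; C9–Cl; C1–C12; C1–C9a; C10–C11.
Forward ring order: butenolide D, cyclohexanone ring A (Michael), butenolide E (appended), pyrroline ring B, then in one flask azepane ring C and, last, the cyclopentane with the six-membered lactam.
Stereochemistry: C10/C11 by imidazolidinone catalysis; C12, C1, C13 from the ring-A closure; C8 and the C9 chloride from one anti aldol; C3/C18 from the sulfinyl auxiliary; C9 by inversion in the shift; C20 by hydrogenation.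
Key step: step 13

Assumption: the (2R,5R)-imidazolidinone and the (S)-sulfinamide are taken as the antipodes that give the drawn configurations (shielded-face model of the enal iminium ion; imine attack anti to tert-butyl); if induction on these substrates runs the other way, the mirror-image controller is used.

Step 1
Reactants: 1 3-methylfuran-2(5H)-one
Product: 2 3-methyl-2-(trimethylsilyloxy)furan
Conditions: Me3SiOTf, Et3N, CH2Cl2, 0 °C; distil
Reagents that add atoms: trimethylsilyl trifluoromethanesulfonate, C[Si](C)(C)OS(=O)(=O)C(F)(F)F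
Why: Soft enolisation of the butenolide by silyl triflate and amine is the standard silyl dienol ether formation leading to 2-silyloxyfurans, and no stereocentre is formed.

Step 2
Reactants: 2 3-methyl-2-(trimethylsilyloxy)furan; 3 (E)-pent-2-enal
Product: 4 butenolide aldehyde
Conditions: (2R,5R)-5-benzyl-2-tert-butyl-3-methylimidazolidin-4-one (20 mol %), 2,4-dinitrobenzoic acid (20 mol %), H2O (2 equiv), CH2Cl2, −70 °C
Reagents that add atoms: none
Why: Iminium-catalysed vinylogous Mukaiyama–Michael addition, in which the furan adds through C5 to the β-carbon of the enal iminium ion, whose shielded face should fix C10 (S) and whose diastereoselective transition state should fix C11 (R), the pair that later becomes the trans ethyl/oxygen relationship on ring A.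

Step 3
Reactants: 4 butenolide aldehyde; 5 2-(2-bromoethyl)-1,3-dioxolane
Product: 7 hydroxy butenolide (both carbinol epimers), via Grignard reagent 6 (not isolated)
Conditions: 5, Mg turnings, THF, 20–25 °C; then 4, THF, −78 °C; saturated aq. NH4Cl
Reagents that add atoms: none
Why: Magnesium insertion into the primary bromide below 30 °C gives the acetal Grignard reagent, which at −78 °C adds to the aldehyde far faster than to the lactone (Grignard addition) and so attaches C1–C3, and the new carbinol centre needs no control because it is oxidised in step 4.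

Step 4
Reactants: 7 hydroxy butenolide (both carbinol epimers)
Product: 8 keto butenolide
Conditions: Dess–Martin periodinane, CH2Cl2, rt
Reagents that add atoms: none
Why: Dess–Martin oxidation of the secondary alcohol is neutral enough to leave the base-sensitive butenolide and the acetal untouched, and no stereocentre is formed.

Step 5
Reactants: 8 keto butenolide
Product: 9 ring-A keto lactone
Conditions: pyrrolidine (30 mol %), AcOH (30 mol %), CHCl3, 40 °C; aqueous work-up
Reagents that add atoms: none
Why: Intramolecular Stork-type enamine Michael addition (6-enolendo-exo-trig) in which only the enamine towards C1 can reach the butenolide β-carbon C12 (the C9 enamine would need a four-membered ring), the tether through C10/C11 forces the cis fusion at C12, the (E)-enamine reacting through the chair with equatorial ethyl should place C2 axial on C1 and hence trans to the C12–C13 bond, and protonation of the lactone enolate on the convex face should set C13 with methyl cis to C1, all without a base strong enough to epimerise the butenolide γ-carbon.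

Step 6
Reactants: 9 ring-A keto lactone
Product: 11 α-chloro ketone (both C9 epimers), via lithium enolate 10 (not isolated)
Conditions: LiN(i-Pr)2, THF, −78 °C; then N-chlorosuccinimide, −78 °C; AcOH quench
Reagents that add atoms: N-chlorosuccinimide, O=C1CCC(=O)N1Cl
Why: Kinetic deprotonation at the less hindered methylene C9 (not tertiary C1 or the lactone α-carbon) followed by electrophilic chlorination of the enolate places the future leaving group regiospecifically at C9, whose configuration is irrelevant because the centre is re-enolised in step 7.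

Step 7
Reactants: 11 α-chloro ketone (both C9 epimers); 12 4-chlorobutanal
Product: 14 chlorohydrin, via boron enolate 13 (not isolated)
Conditions: (c-C6H11)2BCl, Et3N, Et2O, −78 to 0 °C; then 12, −78 °C; pH 7 phosphate buffer, MeOH
Reagents that add atoms: none
Why: Boron-mediated aldol reaction in which enolisation goes to the more acidic chlorine-bearing C9, the ring-locked (E)-enolate reacts through a closed chair transition state (anti relationship of C10 and O8) on the face opposite the pseudoaxial ethyl group, so that one event should set C8 (R) and the quaternary C9 with chlorine cis to ethyl, while the neutral work-up avoids Darzens closure.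

Step 8
Reactants: 14 chlorohydrin
Product: 15 silyl ether
Conditions: t-BuMe2SiOTf, 2,6-lutidine, CH2Cl2, −78 to 0 °C
Reagents that add atoms: tert-butyldimethylsilyl trifluoromethanesulfonate, CC(C)(C)[Si](C)(C)OS(=O)(=O)C(F)(F)F
Why: Silylation with the silyl triflate and a hindered pyridine base is fast on the neopentyl secondary alcohol and non-basic enough to avoid retro-aldol or epoxide formation, it blocks O8 from displacing the chloride later, and any acetal opening by the triflate/lutidine pair would only anticipate step 9.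

Step 9
Reactants: 15 silyl ether
Product: 16 keto aldehyde
Conditions: pyridinium p-toluenesulfonate (cat.), acetone/H2O, 55 °C
Reagents that add atoms: water, O
Why: Mild acid-catalysed acetal hydrolysis frees the C3 aldehyde while the secondary silyl ether, the tertiary chloride, the ketone and the lactone should tolerate the weak acid.

Step 10
Reactants: 16 keto aldehyde; 17 (S)-2-methylpropane-2-sulfinamide
Product: 18 N-sulfinyl aldimine
Conditions: CuSO4, CH2Cl2, rt
Reagents that add atoms: none
Why: Condensation of the sulfinamide with the unhindered aldehyde (the α-quaternary ketone does not react under these conditions) installs the chiral auxiliary on nitrogen as the (E)-aldimine.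

Step 11
Reactants: 18 N-sulfinyl aldimine; 2 3-methyl-2-(trimethylsilyloxy)furan
Product: 19 N-sulfinyl amino butenolide
Conditions: Me3SiOTf (20 mol %), CH2Cl2, −78 °C; then aq. NaHCO3
Reagents that add atoms: none
Why: Lewis-acid promoted vinylogous Mannich reaction in which attack on the imine face opposite the tert-butyl group should set C3 (R) and the open transition state should set C18 (R), giving the 5-(1-aminoalkyl)butenolide that carries C3 and ring E.

Step 12
Reactants: 19 N-sulfinyl amino butenolide
Product: 22 α-chloro imine, via ammonium chloride 20 (not isolated), via amino ketone 21 (not isolated)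
Conditions: HCl (4 M in dioxane), MeOH, 0 °C; evaporate; then NaOAc, 4 Å molecular sieves, CH2Cl2, rt
Reagents that add atoms: none
Why: Acidic methanolysis removes the sulfinyl group and, on buffering, the γ-amino ketone condenses intramolecularly to the five-membered cyclic imine, which should outrun attack of the amine on the tertiary chloride or O-to-N acyl transfer from the neighbouring butenolide, with no stereocentre changed.

Step 13
Reactants: 22 α-chloro imine
Product: 26 bridged lactam silyl ether, via primary iodide 23 (not isolated), via iminium iodide 24 (not isolated), via carbinolamine 25 (not isolated)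
Conditions: NaI, MeCN, 70 °C, high dilution; then AgBF4, NaHCO3, THF/H2O, 0 °C to rt
Reagents that add atoms: water, O
Why: Proposed new method: Finkelstein exchange and attack of the imine nitrogen (its lone pair lies syn to C9) close azepane ring C and give the tricyclic α-chloro iminium ion 24, water adds to C9a to give carbinolamine 25, and Ag+-assisted loss of the tertiary chloride is coupled to a 1,2-shift of C1 from C9a to C9 (semibenzilic, quasi-Favorskii mechanism) that contracts ring A to the cyclopentane, widens the pyrroline to the six-membered lactam and leaves C9a as the bridging carbonyl. The closest known reaction types are the Favorskii ring contraction of 2-chlorocyclohexanones by amines, the Favorskii-type rearrangement of α-chloro ketimines to amides and the indole-to-oxindole 1,2-shift through a 3-chloroindolenine, none of which has yet delivered a bridged, twisted lactam. Ring closures: ring C by nucleophilic N-alkylation (7-exo-tet), then the cyclopentane by backside displacement at C9 by the migrating C9a–C1 bond (a bridged, formally 3-exo-tet transition state), the piperidinone arising from the same shift. Stereocentres: C9 forms with inversion, so the aldol-derived chloride (cis to ethyl) fixes it; C1 migrates with retention; the transient C9a centre needs no control because the carbinolamine epimers equilibrate through 24. The selectivity needed is carbon shift over attack of the carbinolamine oxygen or nitrogen on C9 and over enolisation towards C1: in epimer 25 (hydroxyl cis to chloride, ring B trans-fused) the azepane ring requires N4 gauche to C8, which holds C8 axial and chloride equatorial on ring A, so that the C9a–C1 ring bond and neither heteroatom is antiperiplanar to C9–Cl, whereas the other epimer (hydroxyl and chloride trans-diaxial) can revert through 24; the silyl ether keeps O8 from closing an epoxide, and buffered aqueous silver conditions avoid the enamine and cyclopropaniminium pathways.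

Step 14
Reactants: 26 bridged lactam silyl ether
Product: 27 saturated bridged lactam silyl ether
Conditions: H2 (3 atm), Pd/C, EtOAc, rt
Reagents that add atoms: none
Why: Heterogeneous hydrogenation of the butenolide C19=C20 from the face opposite the C18 substituent should give the cis-disubstituted lactone (C20 R), while the twisted lactam, lactone D and the silyl ether are inert to H2 on Pd/C.

Step 15
Reactants: 27 saturated bridged lactam silyl ether
Product: 28 target CNP0120800.1
Conditions: HF·pyridine, pyridine, THF, 0 °C to rt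
Reagents that add atoms: none
Why: Buffered fluoride desilylation frees the C8 hydroxyl without exposing the twisted lactam or the lactones to hydroxide or alkoxide, and no stereocentre is touched.

**Compound list**
1 | 3-methylfuran-2(5H)-one | CC1=CCOC1=O | starting material
2 | 3-methyl-2-(trimethylsilyloxy)furan | Cc1ccoc1O[Si](C)(C)C | intermediate
3 | (E)-pent-2-enal | CC/C=C/C=O | starting material
4 | butenolide aldehyde, (3S)-3-[(2R)-4-methyl-5-oxo-2,5-dihydrofuran-2-yl]pentanal | CC[C@@H](CC=O)[C@H]1OC(=O)C(C)=C1 | intermediate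
5 | 2-(2-bromoethyl)-1,3-dioxolane | BrCCC1OCCO1 | starting material
6 | Grignard reagent, [2-(1,3-dioxolan-2-yl)ethyl]magnesium bromide | Br[Mg]CCC1OCCO1 | intermediate
7 | hydroxy butenolide, (5R)-5-[(3S)-7-(1,3-dioxolan-2-yl)-5-hydroxyheptan-3-yl]-3-methylfuran-2(5H)-one, both carbinol epimers | CC[C@@H](CC(O)CCC1OCCO1)[C@H]1OC(=O)C(C)=C1 | intermediate
8 | keto butenolide, (5R)-5-[(3S)-7-(1,3-dioxolan-2-yl)-5-oxoheptan-3-yl]-3-methylfuran-2(5H)-one | CC[C@@H](CC(=O)CCC1OCCO1)[C@H]1OC(=O)C(C)=C1 | intermediate
9 | ring-A keto lactone, (3S,3aR,4S,7S,7aR)-4-(1,3-dioxolan-2-ylmethyl)-7-ethyl-3-methyl-3,3a,4,6,7,7a-hexahydro-1-benzofuran-2,5-dione | CC[C@@H]1[C@H]2OC(=O)[C@@H](C)[C@H]2[C@H](CC2OCCO2)C(=O)C1 | intermediate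
10 | lithium enolate of 9 (O–Li on C9a, C9=C9a) | CC[C@@H]1[C@H]2OC(=O)[C@@H](C)[C@H]2[C@H](CC2OCCO2)C(O[Li])=C1 | intermediate
11 | α-chloro ketone, (3S,3aR,4S,7R,7aS)-6-chloro-4-(1,3-dioxolan-2-ylmethyl)-7-ethyl-3-methyl-3,3a,4,6,7,7a-hexahydro-1-benzofuran-2,5-dione, both C6 (stenine C9) epimers | CC[C@@H]1[C@H]2OC(=O)[C@@H](C)[C@H]2[C@H](CC2OCCO2)C(=O)C1Cl | intermediate
12 | 4-chlorobutanal | O=CCCCCl | starting material
13 | dicyclohexylboron enolate of 11 | CC[C@@H]1[C@H]2OC(=O)[C@@H](C)[C@H]2[C@H](CC2OCCO2)C(OB(C2CCCCC2)C2CCCCC2)=C1Cl | intermediate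
14 | chlorohydrin, (3S,3aR,4S,6S,7R,7aS)-6-chloro-6-[(1R)-4-chloro-1-hydroxybutyl]-4-(1,3-dioxolan-2-ylmethyl)-7-ethyl-3-methyl-3,3a,4,6,7,7a-hexahydro-1-benzofuran-2,5-dione | CC[C@@H]1[C@H]2OC(=O)[C@@H](C)[C@H]2[C@H](CC2OCCO2)C(=O)[C@@]1(Cl)[C@H](O)CCCCl | intermediate
15 | silyl ether, the (1R)-O-tert-butyldimethylsilyl ether of 14 | CC[C@@H]1[C@H]2OC(=O)[C@@H](C)[C@H]2[C@H](CC2OCCO2)C(=O)[C@@]1(Cl)[C@H](O[Si](C)(C)C(C)(C)C)CCCCl | intermediate
16 | keto aldehyde, [(3S,3aR,4S,6S,7R,7aS)-6-{(1R)-1-[tert-butyl(dimethyl)silyl]oxy-4-chlorobutyl}-6-chloro-7-ethyl-3-methyl-2,5-dioxooctahydro-1-benzofuran-4-yl]acetaldehyde | CC[C@@H]1[C@H]2OC(=O)[C@@H](C)[C@H]2[C@H](CC=O)C(=O)[C@@]1(Cl)[C@H](O[Si](C)(C)C(C)(C)C)CCCCl | intermediate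
17 | (S)-2-methylpropane-2-sulfinamide | CC(C)(C)[S@@](N)=O | starting material
18 | N-sulfinyl aldimine, the (S at sulfur, E) tert-butanesulfinyl imine of 16 | CC[C@@H]1[C@H]2OC(=O)[C@@H](C)[C@H]2[C@H](C/C=N/[S@@](=O)C(C)(C)C)C(=O)[C@@]1(Cl)[C@H](O[Si](C)(C)C(C)(C)C)CCCCl | intermediate
19 | N-sulfinyl amino butenolide, (S)-sulfinamide of the (3R)-amine carrying the (18R)-4-methyl-5-oxo-2,5-dihydrofuran-2-yl group at C3 | CC[C@@H]1[C@H]2OC(=O)[C@@H](C)[C@H]2[C@H](C[C@H]([C@H]3C=C(C)C(=O)O3)N[S@@](=O)C(C)(C)C)C(=O)[C@@]1(Cl)[C@H](O[Si](C)(C)C(C)(C)C)CCCCl | intermediate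
20 | ammonium chloride formed from 19 by loss of the sulfinyl group | CC[C@@H]1[C@H]2OC(=O)[C@@H](C)[C@H]2[C@H](C[C@H]([C@H]3C=C(C)C(=O)O3)[NH3+])C(=O)[C@@]1(Cl)[C@H](O[Si](C)(C)C(C)(C)C)CCCCl.[Cl-] | intermediate
21 | amino ketone, free base of 20 | CC[C@@H]1[C@H]2OC(=O)[C@@H](C)[C@H]2[C@H](C[C@H]([C@H]3C=C(C)C(=O)O3)N)C(=O)[C@@]1(Cl)[C@H](O[Si](C)(C)C(C)(C)C)CCCCl | intermediate
22 | α-chloro imine, 1-pyrroline ring B (N4=C9a) fused to ring A, stenine locants (1S,3R,8R,9R,10R,11S,12R,13S,18R) | CC[C@@H]1[C@H]2OC(=O)[C@@H](C)[C@H]2[C@@H]2C[C@H]([C@H]3C=C(C)C(=O)O3)N=C2[C@@]1(Cl)[C@H](O[Si](C)(C)C(C)(C)C)CCCCl | intermediate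
23 | primary iodide corresponding to 22 (C5–I) | CC[C@@H]1[C@H]2OC(=O)[C@@H](C)[C@H]2[C@@H]2C[C@H]([C@H]3C=C(C)C(=O)O3)N=C2[C@@]1(Cl)[C@H](O[Si](C)(C)C(C)(C)C)CCCI | intermediate
24 | iminium iodide, tricyclic 9-chloro N4=C9a iminium salt with rings A, B, C, D | CC[C@@H]1[C@H]2OC(=O)[C@@H](C)[C@H]2[C@@H]2C[C@H]([C@H]3C=C(C)C(=O)O3)[N+]3=C2[C@@]1(Cl)[C@H](O[Si](C)(C)C(C)(C)C)CCC3.[I-] | intermediate
25 | carbinolamine, (9S,9aS)-9-chloro-9a-hydroxy tricyclic amine | CC[C@@H]1[C@H]2OC(=O)[C@@H](C)[C@H]2[C@@H]2C[C@H]([C@H]3C=C(C)C(=O)O3)N3CCC[C@@H](O[Si](C)(C)C(C)(C)C)[C@]1(Cl)[C@@]23O | intermediate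
26 | bridged lactam silyl ether with butenolide E, (1S,3R,8R,9S,10S,11S,12R,13S,18R) | CC[C@@H]1[C@H]2OC(=O)[C@@H](C)[C@H]2[C@@H]2C[C@H]([C@H]3C=C(C)C(=O)O3)N3CCC[C@@H](O[Si](C)(C)C(C)(C)C)[C@@]12C3=O | intermediate
27 | saturated bridged lactam silyl ether, 8-O-tert-butyldimethylsilyl ether of the target, (1S,3R,8R,9S,10S,11S,12R,13S,18R,20R) | CC[C@@H]1[C@H]2OC(=O)[C@@H](C)[C@H]2[C@@H]2C[C@H]([C@H]3C[C@@H](C)C(=O)O3)N3CCC[C@@H](O[Si](C)(C)C(C)(C)C)[C@@]12C3=O | intermediate
28 | target CNP0120800.1, the 8-hydroxy bridged lactam (1S,3R,8R,9S,10S,11S,12R,13S,18R,20R) | CC[C@@H]1[C@H]2OC(=O)[C@@H](C)[C@H]2[C@@H]2C[C@H]([C@H]3C[C@@H](C)C(=O)O3)N3CCC[C@@H](O)[C@@]12C3=O | target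

**Summary**
Total step count: 15. Longest linear sequence: 15 steps (1 to 28).

Steps most likely to fail:

1. Step 13 (Proposed new method). What may go wrong: the seven-membered N-alkylation may be slow enough for the tertiary chloride to eliminate or to be removed reductively by iodide; after ionisation the carbinolamine oxygen of the other C9a epimer may capture C9 instead of the carbon migrating; the strained lactam may be opened hydrolytically during work-up. The fallback, using known reaction classes, sets out from 11 and comes back at 27. It runs the ring contraction before the seven-membered ring exists, so that an ordinary planar lactam results, and closes the strained ring last by olefin metathesis. Boron enolate 13 is combined with acrolein in place of 12 to give vinyl chlorohydrin F1. Silylation as in step 8 gives silyl ether F2, acetal hydrolysis vinyl keto aldehyde F3, condensation with 17 vinyl N-sulfinyl aldimine F4, the vinylogous Mannich reaction with 2 vinyl N-sulfinyl amino butenolide F5, and HCl/MeOH followed by NaOAc the vinyl α-chloro imine F6. N-Alkylation of the imine with allyl bromide (MeCN, 50 °C) gives N-allyl iminium bromide F7, and aqueous AgBF4/NaHCO3 then effects the Favorskii-type rearrangement of the α-chloro ketiminium salt to N-allyl lactam F8, in which the cyclopentane is in place and the amide is planar. Ring-closing metathesis (second-generation Hoveyda–Grubbs catalyst, toluene, 80 °C, dilute) between the N-allyl and C8 vinyl groups closes ring C as didehydro bridged lactam F9, and the hydrogenation of step 14 saturates C6=C7 together with the butenolide to give 27.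

2. Step 7. What may go wrong: poor facial discrimination or erosion of the anti relationship with the fully substituted chloro enolate, sluggish addition at the hindered carbon, or Darzens closure of the aldolate. The fallback sets out from 11 and comes back at 14, replacing the aldol by C-acylation and reagent-controlled reduction. Soft enolisation (MgBr2·OEt2, i-Pr2NEt) and C-acylation with 4-chlorobutanoyl chloride give α-chloro β-diketone F10. Corey–Bakshi–Shibata reduction ((S)-methyl oxazaborolidine, BH3·SMe2) of the less hindered side-chain carbonyl then sets C8 by reagent control and gives 14.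

3. Step 5. What may go wrong: epimerisation of the butenolide γ-carbon C11 under the amine, low reactivity of the ketone enamine towards the butenolide, or an epimer mixture at C1/C13 if the enamine geometry or the chair preference is not clean. The fallback sets out from 4 and comes back at 9, making the donor acidic enough for a carbonate base. Addition of lithiated 2-[2-(phenylsulfonyl)ethyl]-1,3-dioxolane (n-butyllithium, THF, −78 °C) to 4 gives β-hydroxy sulfone F11, Dess–Martin oxidation β-keto sulfone F12, and Cs2CO3 in MeCN the cyclised keto sulfone F13 by intramolecular Michael addition. SmI2 in THF/MeOH then removes the sulfonyl group with protonation at C1 to give 9.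

Further compounds
F1 | step 13 | vinyl chlorohydrin | CC[C@@H]1[C@H]2OC(=O)[C@@H](C)[C@H]2[C@H](CC2OCCO2)C(=O)[C@@]1(Cl)[C@H](O)C=C
F2 | step 13 | silyl ether of F1 | CC[C@@H]1[C@H]2OC(=O)[C@@H](C)[C@H]2[C@H](CC2OCCO2)C(=O)[C@@]1(Cl)[C@H](O[Si](C)(C)C(C)(C)C)C=C
F3 | step 13 | vinyl keto aldehyde | CC[C@@H]1[C@H]2OC(=O)[C@@H](C)[C@H]2[C@H](CC=O)C(=O)[C@@]1(Cl)[C@H](O[Si](C)(C)C(C)(C)C)C=C
F4 | step 13 | vinyl N-sulfinyl aldimine | CC[C@@H]1[C@H]2OC(=O)[C@@H](C)[C@H]2[C@H](C/C=N/[S@@](=O)C(C)(C)C)C(=O)[C@@]1(Cl)[C@H](O[Si](C)(C)C(C)(C)C)C=C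
F5 | step 13 | vinyl N-sulfinyl amino butenolide | CC[C@@H]1[C@H]2OC(=O)[C@@H](C)[C@H]2[C@H](C[C@H]([C@H]3C=C(C)C(=O)O3)N[S@@](=O)C(C)(C)C)C(=O)[C@@]1(Cl)[C@H](O[Si](C)(C)C(C)(C)C)C=C
F6 | step 13 | vinyl α-chloro imine | CC[C@@H]1[C@H]2OC(=O)[C@@H](C)[C@H]2[C@@H]2C[C@H]([C@H]3C=C(C)C(=O)O3)N=C2[C@@]1(Cl)[C@H](O[Si](C)(C)C(C)(C)C)C=C
F7 | step 13 | N-allyl iminium bromide | CC[C@@H]1[C@H]2OC(=O)[C@@H](C)[C@H]2[C@@H]2C[C@H]([C@H]3C=C(C)C(=O)O3)[N+](CC=C)=C2[C@@]1(Cl)[C@H](O[Si](C)(C)C(C)(C)C)C=C.[Br-]
F8 | step 13 | N-allyl lactam | CC[C@@H]1[C@H]2OC(=O)[C@@H](C)[C@H]2[C@@H]2C[C@H]([C@H]3C=C(C)C(=O)O3)N(CC=C)C(=O)[C@]12[C@H](O[Si](C)(C)C(C)(C)C)C=C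
F9 | step 13 | didehydro bridged lactam | CC[C@@H]1[C@H]2OC(=O)[C@@H](C)[C@H]2[C@@H]2C[C@H]([C@H]3C=C(C)C(=O)O3)N3CC=C[C@@H](O[Si](C)(C)C(C)(C)C)[C@@]12C3=O
F10 | step 7 | α-chloro β-diketone | CC[C@@H]1[C@H]2OC(=O)[C@@H](C)[C@H]2[C@H](CC2OCCO2)C(=O)[C@@]1(Cl)C(=O)CCCCl
F11 | step 5 | β-hydroxy sulfone | CC[C@@H](CC(O)C(CC1OCCO1)S(=O)(=O)c1ccccc1)[C@H]1OC(=O)C(C)=C1
F12 | step 5 | β-keto sulfone | CC[C@@H](CC(=O)C(CC1OCCO1)S(=O)(=O)c1ccccc1)[C@H]1OC(=O)C(C)=C1
F13 | step 5 | cyclised keto sulfone | CC[C@@H]1[C@H]2OC(=O)[C@@H](C)[C@H]2C(CC2OCCO2)(S(=O)(=O)c2ccccc2)C(=O)C1
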